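## Structural features

The target is a sesquineolignan of three oxygenated benzene rings and two three-carbon units: ring A (4-hydroxy-3-methoxyphenyl) stands on C7 of a glycerol chain C7–C8–C9, C8 is joined through an ether oxygen to C4 of ring B (3,5-dimethoxyphenyl), and C1 of ring B is joined to C2 of a 2,3-dihydrobenzofuran whose benzo ring (ring C) carries a methoxy group at C7 and a formyl group at C5, with a hydroxymethyl group (C9') on C3. The four stereocentres form two adjacent pairs, C7 (S)/C8 (R) in the chain (erythro) and C2 (R)/C3 (S) in the heterocycle (trans); ring B keeps the pairs apart, so neither can steer the other. The fragile points are the aldehyde, the C7 alcohol (benzylic to a para-hydroxyaryl ring, so it ionises in acid) and the C2–O1 bond, which is benzylic and para to the ring B oxygen and can open through a quinone methide whenever that oxygen is a free phenoxide. All three rings are electron-rich, which limits strong oxidants and electrophiles. The real difficulty is twofold: the absolute configuration at C2, a centre with no neighbouring handle, and the erythro relation across C8, an α-aryloxy carbon bound to a doubly ortho-substituted phenol oxygen. The key step uses the fact that C2 is a CH bonded only to O1, ring B and C3 and lies 1,5 to C3, which is bonded to C3a of ring C and to a carbon (C9') that can be an ester; C2 can therefore begin as the OCH2 of a benzyl aryl ether and C3 as the carbene carbon of an aryldiazoacetate. After that closure C3 is α to an ester and benzylic, so the trans relation can be reached by equilibration without touching C2.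

## Logic of the disconnections

**23 ⇒ 21.** No skeletal bond is cut; three O–Si bonds and the two acetal C–O bonds are restored. The aldehyde, the ring A phenol and both primary alcohols must be masked while organometallic and hydride reagents are used, and one final operation removes all masks. The forward step must not ionise C7, so fluoride is used first and only brief, dilute acid afterwards.

**21 ⇒ 17 + 20.** The C7–C1 bond of ring A is cut. C7 becomes an aldehyde carbon next to the already fixed C8, and ring A arrives as a nucleophile. This removes a ring and a stereocentre at once. The forward addition must take the Felkin–Anh face (aryloxy group anti to the incoming aryl) to give the erythro pair, which calls for non-chelating conditions, a bulky silyl group on O9 and an aldehyde that is not allowed to epimerise.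

**17 ⇒ 15 ⇒ 14 ⇒ 12 + 13.** The C7=O group is traced back to a vinyl group, and then the C8–O bond to ring B is cut. In 14, C8 is allylic, so the ether bond can be made by a zerovalent-palladium allylic substitution in which a chiral ligand fixes C8 from racemic 13. The whole chain shrinks to a four-carbon commodity. The forward demands are branched regioselectivity with a hindered phenol and an alkene cleavage that spares three electron-rich rings.

**12 ⇒ 11 ⇒ 10 ⇒ 9.** No skeletal bond is cut: the benzyl C–O bond is restored, CH2OH goes back to the ester, and C3 is inverted. The order matters.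
- C3 is equilibrated while the ring B oxygen is still capped, and the cap comes off only after C3 has lost its acidity.
- A silyl ether at that oxygen was weighed and set aside. It would face methoxide in the epimerisation, and a free phenoxide para to C2 could open the ring through a quinone methide while C3 is still labile, which would drain the enantiomeric purity.
- A benzyl ether survives methoxide and hydride, and it is the design change made in the precursor.

**9 ⇒ 8.** The C2–C3 bond is cut (key step). Ring and both ring stereocentres fall away to an achiral diazo ester in which the future C2 is an OCH2 group. The forward step must distinguish two enantiotopic hydrogens under catalyst control and must prefer the 1,5 site to every other C–H bond and to carbene dimerisation.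

**8 ⇒ 7 ⇒ 6.** The diazo group is removed, then the C3–C3a bond is cut between ring C and an acetate unit. The aryl iodide is the natural handle, since it is already present in 4. The forward coupling has to work next to a bulky ortho benzyloxy group and needs the aldehyde masked.

**6 ⇒ 5 ⇒ 3 + 4.** The acetal is opened, and the benzylic C–O bond (future C2–O1) is cut. The phenol 4 is acidic enough for a redox condensation with the alcohol 3, so no electron-rich benzylic halide, which would ionise readily, has to be made. The acetal must be installed under acid mild enough to spare the electron-rich benzyl aryl ether.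

**3 ⇒ 2 ⇒ 1 and 20 ⇒ 19 ⇒ 18.** Only heteroatom bonds and one C–Mg bond are involved: O-benzylation and reduction on one side, O-silylation and magnesium insertion on the other. Both lines end at commodity phenols.

## Other disconnections considered

**Alternative 1:** The C7–O bond of the chain is cut. The precursor A1 is the 7-deoxy compound carrying a free ring A phenol and a tert-butyl carbonate on O9. In the forward direction Ag2O would take A1 to the ring A quinone methide A2, and the carbonate carbonyl oxygen would add to C7 with loss of isobutene to give the six-membered cyclic carbonate A3.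
- In its favour: the oxygen is delivered within a six-membered ring in which aryl and aryloxy can both lie equatorial, so the erythro pair should follow from ring strain rather than from the face selectivity of an open-chain aldehyde. On this point the alternative is the better plan. It also avoids the epimerisable aldehyde 17 and any organometallic reagent.
- Against it here: A1 needs a secondary C8–O bond to the hindered ring B phenol made with defined configuration and without the help of an allyl system. Ring A has a free ortho position, so one-electron coupling at the phenol competes with two-electron oxidation at C7; clean oxidation of this kind is typical of 2,6-disubstituted phenols. A2 can also lose the C8 hydrogen.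
- Comparison: this alternative replaces only the endgame and says nothing about C2 and C3, so it could be joined to the chosen key step. In step count it is about equal (carbonate formation, oxidation, carbonate hydrolysis against silylation, cleavage, addition).

**Alternative 2:** The O1–C2 bond is cut. The precursor A4 is an open 1,2-diarylpropane with one stereocentre (future C3) and two free phenols. Ag2O would oxidise the ring B phenol to the quinone methide A5, and the ring C phenol would add to the methide carbon (5-exo-trig) to give A6.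
- In its favour: the 2,6-dimethoxyphenol of ring B is the ideal substrate for this oxidation, and the ring C phenol is deactivated by the formyl group, so chemoselectivity is inherent. The trans ring arises directly and the aldehyde needs no mask at this stage. No diazo compound and no rhodium are needed, and ring B emerges as the free phenol ready for etherification. On reagent simplicity, handling safety and protecting-group economy around the ring closure it is equal or better.
- Against it: the stereocentre of A4 must be set beforehand by other means, most plausibly with a stoichiometric auxiliary. A5 carries an acidic hydrogen at that very centre and can tautomerise to a stilbene, which erases it. The trans/cis ratio is fixed in the closure and cannot be corrected later, because C3 then bears a CH2O group.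
- Comparison: the chosen plan sets C2 with a catalyst and corrects C3 thermodynamically, while this one relays everything from a centre that is at risk during the key step. The step counts are comparable.

**Alternative 3:** The C3a–C3 bond and the C9'–O bond are cut. The precursor A7 is the ring C iodide carrying an (R)-1-arylallyl ether. Homolysis of the C–I bond (tin hydride or photoredox initiation) would give a σ-radical at C3a that adds 5-exo to the vinyl group, and the resulting primary radical is capped by TEMPO to give A8.
- In its favour: one step makes the ring, the C3 stereocentre and the C9' oxygen at the final oxidation level, so no epimerisation and no ester reduction are needed. The iodide of 4 is used directly and the closure is a very fast radical cyclisation. On step economy it is equal or better.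
- Against it: C2 must already be in place in A7, a doubly activated (allylic, benzylic, electron-rich) secondary aryl ether that is hard to make enantiopure and prone to ionise. The trans/cis ratio of the 5-exo closure is kinetic and usually moderate, and it cannot be repaired. The N–O bond needs a separate reductive cleavage.
- Comparison: the absolute control is moved to an earlier and harder problem, whereas the chosen plan creates C2 from a CH2 group under catalyst control.

Key step: step 7

## Remarks on the chemistry

- Assumption 1: Rh2(S-PTTL)4 is taken, by analogy with simpler 2-benzyloxyphenyl diazoacetates, to give the 2R ring; should the sense be opposite on this substrate, Rh2(R-PTTL)4 is used with no other change.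
- Assumption 2: the (R,R)-configured Trost ligand is taken to give the 2S ether 14 in step 11; otherwise the (S,S)-ligand is used.
- Descriptors: the cis ester 9 is (2R,3S), the trans ester 10 is (2R,3R) and the trans alcohol 11 is again (2R,3S). The letter at C3 follows the CIP ranking of ester against CH2OH, not a change of geometry between 10 and 11.
- The ring B oxygen is carried as a benzyl ether, for the reasons given under 12 ⇒ 9.
- The catalyst is a phthalimido-tert-leucinate, because the insertion site is a methylene group, where arylsulfonylprolinate catalysts discriminate less well than at methine sites.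

## Route

Step 1
Reactants: 1 syringaldehyde
Product: 2 4-benzyloxy-3,5-dimethoxybenzaldehyde
Conditions: BnBr, K2CO3, DMF, 60 °C
Reagents that add atoms: benzyl bromide, BrCc1ccccc1
Why: Williamson etherification of an acidic phenol with a primary benzylic bromide; the benzyl group is stable to every base, hydride and carbene used before step 10.

Step 2
Reactants: 2 4-benzyloxy-3,5-dimethoxybenzaldehyde
Product: 3 (4-benzyloxy-3,5-dimethoxyphenyl)methanol
Conditions: NaBH4, MeOH, 0 °C
Reagents that add atoms: none
Why: Borohydride reduction of an aryl aldehyde; nothing else in the molecule is reducible under these conditions.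

Step 3
Reactants: 3 (4-benzyloxy-3,5-dimethoxyphenyl)methanol; 4 5-iodovanillin
Product: 5 4-[(4-benzyloxy-3,5-dimethoxyphenyl)methoxy]-3-iodo-5-methoxybenzaldehyde
Conditions: PPh3, DIAD, THF, 0 °C to rt
Reagents that add atoms: none
Why: Mitsunobu etherification; the phenol of 4 is made acidic by the para formyl group and the alcohol is primary, so the ether forms without the need for an electron-rich benzylic halide that would ionise easily.

Step 4
Reactants: 5 4-[(4-benzyloxy-3,5-dimethoxyphenyl)methoxy]-3-iodo-5-methoxybenzaldehyde
Product: 6 2-{4-[(4-benzyloxy-3,5-dimethoxyphenyl)methoxy]-3-iodo-5-methoxyphenyl}-1,3-dioxolane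
Conditions: ethylene glycol, HC(OEt)3, PPTS (cat.), toluene, 60 °C
Reagents that add atoms: ethylene glycol, OCCO
Why: Acetalisation driven by an orthoformate as water scavenger; the weak pyridinium acid is chosen so that the electron-rich benzyl aryl ether is not solvolysed, and the acetal masks the aldehyde against the zinc enolate, the carbene, hydride and the Grignard reagent.

Step 5
Reactants: 6 2-{4-[(4-benzyloxy-3,5-dimethoxyphenyl)methoxy]-3-iodo-5-methoxyphenyl}-1,3-dioxolane
Product: 7 methyl 2-{2-[(4-benzyloxy-3,5-dimethoxyphenyl)methoxy]-5-(1,3-dioxolan-2-yl)-3-methoxyphenyl}acetate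
Conditions: BrZnCH2CO2Me (2 equiv; from BrCH2CO2Me, Zn dust, TMSCl cat., THF), Pd2(dba)3 (2.5 mol %), XPhos (10 mol %), THF, 60 °C
Reagents that add atoms: bromo(2-methoxy-2-oxoethyl)zinc, COC(=O)C[Zn]Br
Why: Palladium-catalysed α-arylation of a Reformatsky reagent (Negishi-type coupling of a zinc enolate with an aryl iodide); the neutral zinc enolate tolerates the acetal and the ethers, and the bulky biarylphosphine handles the ortho benzyloxy group.

Step 6
Reactants: 7 methyl 2-{2-[(4-benzyloxy-3,5-dimethoxyphenyl)methoxy]-5-(1,3-dioxolan-2-yl)-3-methoxyphenyl}acetate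
Product: 8 methyl 2-diazo-2-{2-[(4-benzyloxy-3,5-dimethoxyphenyl)methoxy]-5-(1,3-dioxolan-2-yl)-3-methoxyphenyl}acetate
Conditions: p-ABSA, DBU, MeCN, 0 °C to rt
Reagents that add atoms: 4-acetamidobenzenesulfonyl azide, CC(=O)Nc1ccc(cc1)S(=O)(=O)N=[N+]=[N-]
Why: Regitz diazo transfer to an arylacetate, whose benzylic α-hydrogens are acidic enough for an amidine base; no other position in 7 is deprotonated.

Step 7
Reactants: 8 methyl 2-diazo-2-{2-[(4-benzyloxy-3,5-dimethoxyphenyl)methoxy]-5-(1,3-dioxolan-2-yl)-3-methoxyphenyl}acetate
Product: 9 methyl (2R,3S)-2-(4-benzyloxy-3,5-dimethoxyphenyl)-5-(1,3-dioxolan-2-yl)-7-methoxy-2,3-dihydro-1-benzofuran-3-carboxylate (cis)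
Conditions: Rh2(S-PTTL)4 [dirhodium tetrakis(N-phthaloyl-(S)-tert-leucinate)] (1 mol %), toluene, 4 Å MS, −60 °C, slow addition of 8
Reagents that add atoms: none
Why: The dirhodium tetracarboxylate takes N2 from 8 and forms a donor–acceptor carbene of divalent rhodium, with ring C as donor and the ester as acceptor. The carbene carbon then takes one hydrogen of the ArO–CH2 group in a concerted, asynchronous three-centre transition state with hydride-transfer character, the developing positive charge being carried by the ether oxygen and by the para-alkoxy ring B. The closest known reaction type is the enantioselective intramolecular C–H insertion of methyl 2-(2-benzyloxyphenyl)-2-diazoacetates with chiral dirhodium carboxylates, which gives cis-2-aryl-2,3-dihydrobenzofuran-3-carboxylates. The dihydrofuran ring closes by 1,5-insertion (carbene carbon, C3a, C7a, O1, CH2), forming the C2–C3 bond in the five-membered mode that such carbenes prefer. C2 is fixed by the catalyst, whose chiral carboxylate pocket decides which of the two enantiotopic benzylic hydrogens is replaced. C3 is set cis to the aryl group by the geometry of the insertion transition state, and its configuration is not critical because step 8 equilibrates it, so a cis/trans mixture of the same C2 configuration would converge as well. The step needs site selectivity and chemoselectivity: only the ArO–CH2 group lies 1,5 to the carbene, whereas the methoxy groups, the acetal C–H and the PhCH2O group on ring B are out of intramolecular reach. Dimerisation and intermolecular insertion are held back by low temperature, dilution and slow addition.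

Step 8
Reactants: 9 methyl (2R,3S)-2-(4-benzyloxy-3,5-dimethoxyphenyl)-5-(1,3-dioxolan-2-yl)-7-methoxy-2,3-dihydro-1-benzofuran-3-carboxylate
Product: 10 methyl (2R,3R)-2-(4-benzyloxy-3,5-dimethoxyphenyl)-5-(1,3-dioxolan-2-yl)-7-methoxy-2,3-dihydro-1-benzofuran-3-carboxylate (trans)
Conditions: NaOMe (0.3 equiv), MeOH–THF, 0 °C to rt
Reagents that add atoms: none
Why: Base-mediated epimerisation through the ester enolate gives the more stable trans isomer, with aryl and ester on opposite faces. Ring opening by loss of the aryloxide would be the reverse of a 5-endo-trig closure and is stereoelectronically disfavoured, and the benzyl cap keeps ring B from forming a phenoxide, so C2 is untouched.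

Step 9
Reactants: 10 methyl (2R,3R)-2-(4-benzyloxy-3,5-dimethoxyphenyl)-5-(1,3-dioxolan-2-yl)-7-methoxy-2,3-dihydro-1-benzofuran-3-carboxylate
Product: 11 [(2R,3S)-2-(4-benzyloxy-3,5-dimethoxyphenyl)-5-(1,3-dioxolan-2-yl)-7-methoxy-2,3-dihydro-1-benzofuran-3-yl]methanol
Conditions: LiAlH4, THF, 0 °C
Reagents that add atoms: none
Why: Hydride reduction of the ester to the primary alcohol; after this C3 is no longer acidic, so the trans relation is locked, and acetal and ethers are inert to the reagent.

Step 10
Reactants: 11 [(2R,3S)-2-(4-benzyloxy-3,5-dimethoxyphenyl)-5-(1,3-dioxolan-2-yl)-7-methoxy-2,3-dihydro-1-benzofuran-3-yl]methanol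
Product: 12 4-[(2R,3S)-5-(1,3-dioxolan-2-yl)-3-(hydroxymethyl)-7-methoxy-2,3-dihydro-1-benzofuran-2-yl]-2,6-dimethoxyphenol
Conditions: H2 (1 atm), palladium on carbon (10 %), EtOAc, rt, stopped at full conversion
Reagents that add atoms: none
Why: Hydrogenolysis of a primary benzyl aryl ether, which should be much faster than cleavage of the cyclic secondary C2–O1 ether or of the aryl acetal in a neutral, aprotic solvent. If the ring opened reversibly at the phenoxide stage later, it would reclose trans to the now fixed C3.

Step 11
Reactants: 12 4-[(2R,3S)-5-(1,3-dioxolan-2-yl)-3-(hydroxymethyl)-7-methoxy-2,3-dihydro-1-benzofuran-2-yl]-2,6-dimethoxyphenol; 13 2-vinyloxirane (racemic)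
Product: 14 (2S)-2-{4-[(2R,3S)-5-(1,3-dioxolan-2-yl)-3-(hydroxymethyl)-7-methoxy-2,3-dihydro-1-benzofuran-2-yl]-2,6-dimethoxyphenoxy}but-3-en-1-ol
Conditions: Pd2(dba)3·CHCl3 (2.5 mol %), (R,R)-DACH-phenyl Trost ligand, N,N'-[(1R,2R)-cyclohexane-1,2-diyl]bis[2-(diphenylphosphino)benzamide] (7.5 mol %), CH2Cl2, rt, 13 (2 equiv) added slowly
Reagents that add atoms: none
Why: Palladium-catalysed asymmetric allylic etherification of a vinyl epoxide (dynamic kinetic asymmetric transformation). Zerovalent palladium opens 13 to an alkoxide-bearing π-allyl complex whose diastereomers interconvert, the phenol protonates the alkoxide, and the phenoxide attacks the adjacent allyl terminus inside the chiral pocket, which sets C8 and gives the branched ether. The primary alcohol of 12 does not compete, because aliphatic alcohols need a boron co-catalyst for this reaction.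

Step 12
Reactants: 14 (2S)-2-{4-[(2R,3S)-5-(1,3-dioxolan-2-yl)-3-(hydroxymethyl)-7-methoxy-2,3-dihydro-1-benzofuran-2-yl]-2,6-dimethoxyphenoxy}but-3-en-1-ol
Product: 15 bis(tert-butyldimethylsilyl) ether of 14 (both primary hydroxyls silylated; 2S in the chain and 2R,3S in the ring retained)
Conditions: TBSCl (2.5 equiv), imidazole, DMF, rt
Reagents that add atoms: tert-butyldimethylsilyl chloride, CC(C)(C)[Si](C)(C)Cl
Why: Standard silylation of two primary alcohols in one operation; the bulky, non-chelating silyl group on O9 is what later favours Felkin–Anh addition.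

Step 13
Reactants: 15 bis(tert-butyldimethylsilyl) ether of 14
Product: 17 (2R)-2-{4-[(2R,3S)-3-(tert-butyldimethylsilyloxymethyl)-5-(1,3-dioxolan-2-yl)-7-methoxy-2,3-dihydro-1-benzofuran-2-yl]-2,6-dimethoxyphenoxy}-3-(tert-butyldimethylsilyloxy)propanal, via vicinal diol 16 (not isolated)
Conditions: OsO4 (2 mol %), NaIO4 (4 equiv), 2,6-lutidine (2 equiv), dioxane–H2O 3:1, rt; crude aldehyde used at once
Reagents that add atoms: osmium tetroxide, O=[Os](=O)(=O)=O (oxygen donor, restored by NaIO4); sodium periodate, [Na+].[O-]I(=O)(=O)=O
Why: Lemieux–Johnson cleavage (dihydroxylation, then periodate glycol cleavage) of a terminal alkene. It is preferred to ozone because of the three electron-rich rings, and the lutidine buffer protects the acetal and the α-stereocentre of the aldehyde.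

Step 14
Reactants: 18 4-bromo-2-methoxyphenol
Product: 19 (4-bromo-2-methoxyphenoxy)(tert-butyl)dimethylsilane
Conditions: TBSCl, imidazole, DMF, rt
Reagents that add atoms: tert-butyldimethylsilyl chloride, CC(C)(C)[Si](C)(C)Cl
Why: Silylation of the phenol removes the acidic hydrogen so that the aryl bromide can be turned into a Grignard reagent.

Step 15
Reactants: 19 (4-bromo-2-methoxyphenoxy)(tert-butyl)dimethylsilane; 17 (2R)-2-aryloxy-3-silyloxypropanal from step 13
Product: 21 (1S,2R)-1-[4-(tert-butyldimethylsilyloxy)-3-methoxyphenyl]-2-{4-[(2R,3S)-3-(tert-butyldimethylsilyloxymethyl)-5-(1,3-dioxolan-2-yl)-7-methoxy-2,3-dihydro-1-benzofuran-2-yl]-2,6-dimethoxyphenoxy}-3-(tert-butyldimethylsilyloxy)propan-1-ol, via arylmagnesium bromide 20 (not isolated)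
Conditions: 19, Mg turnings, BrCH2CH2Br (cat.), THF, rt to 40 °C; then 17, THF, −78 °C; sat. aq NH4Cl
Reagents that add atoms: magnesium, [Mg] (held in 20, not in 21)
Why: Grignard addition to an α-aryloxy aldehyde under Felkin–Anh (polar) control: the aryloxy group stands anti to the incoming aryl and the nucleophile passes the α-hydrogen, which gives the anti (erythro) pair and hence 7S from 8R. THF, low temperature, the weakly basic aryl ether oxygen and the silyl group on O9 all work against a chelated transition state.

Step 16
Reactants: 21 (1S,2R)-configured tris-silyl ether acetal from step 15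
Product: 23 (2R,3S)-2-{4-[(1S,2R)-1,3-dihydroxy-1-(4-hydroxy-3-methoxyphenyl)propan-2-yl]oxy-3,5-dimethoxyphenyl}-3-(hydroxymethyl)-7-methoxy-2,3-dihydro-1-benzofuran-5-carbaldehyde (the target), via desilylated acetal 22 (not isolated)
Conditions: n-Bu4NF (4 equiv), AcOH (4 equiv), THF, 0 °C to rt; then 1 M aq HCl, THF, 0 °C to rt, short contact
Reagents that add atoms: water, O
Why: Fluoride cleaves the two alkyl silyl ethers and the aryl silyl ether, buffered so that no strongly basic phenoxide persists. The acetal of a para-alkoxybenzaldehyde then hydrolyses in dilute acid within a time too short to ionise the C7 alcohol.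

## Compound list

1 | syringaldehyde (4-hydroxy-3,5-dimethoxybenzaldehyde) | COc1cc(C=O)cc(OC)c1O | starting material
2 | 4-benzyloxy-3,5-dimethoxybenzaldehyde | COc1cc(C=O)cc(OC)c1OCc1ccccc1 | intermediate
3 | (4-benzyloxy-3,5-dimethoxyphenyl)methanol | COc1cc(CO)cc(OC)c1OCc1ccccc1 | intermediate
4 | 5-iodovanillin (4-hydroxy-3-iodo-5-methoxybenzaldehyde) | COc1cc(C=O)cc(I)c1O | starting material
5 | 4-[(4-benzyloxy-3,5-dimethoxyphenyl)methoxy]-3-iodo-5-methoxybenzaldehyde | COc1cc(C=O)cc(I)c1OCc1cc(OC)c(OCc2ccccc2)c(OC)c1 | intermediate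
6 | 2-{4-[(4-benzyloxy-3,5-dimethoxyphenyl)methoxy]-3-iodo-5-methoxyphenyl}-1,3-dioxolane | COc1cc(C2OCCO2)cc(I)c1OCc1cc(OC)c(OCc2ccccc2)c(OC)c1 | intermediate
7 | methyl 2-{2-[(4-benzyloxy-3,5-dimethoxyphenyl)methoxy]-5-(1,3-dioxolan-2-yl)-3-methoxyphenyl}acetate | COC(=O)Cc1cc(C2OCCO2)cc(OC)c1OCc1cc(OC)c(OCc2ccccc2)c(OC)c1 | intermediate
8 | methyl 2-diazo-2-{2-[(4-benzyloxy-3,5-dimethoxyphenyl)methoxy]-5-(1,3-dioxolan-2-yl)-3-methoxyphenyl}acetate (key-step precursor) | COC(=O)C(=[N+]=[N-])c1cc(C2OCCO2)cc(OC)c1OCc1cc(OC)c(OCc2ccccc2)c(OC)c1 | intermediate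
9 | methyl (2R,3S)-2-(4-benzyloxy-3,5-dimethoxyphenyl)-5-(1,3-dioxolan-2-yl)-7-methoxy-2,3-dihydro-1-benzofuran-3-carboxylate (cis; key-step product) | c1ccccc1COc1c(OC)cc([C@@H]2Oc3c(OC)cc(C4OCCO4)cc3[C@@H]2C(=O)OC)cc1OC | intermediate
10 | methyl (2R,3R)-2-(4-benzyloxy-3,5-dimethoxyphenyl)-5-(1,3-dioxolan-2-yl)-7-methoxy-2,3-dihydro-1-benzofuran-3-carboxylate (trans) | c1ccccc1COc1c(OC)cc([C@@H]2Oc3c(OC)cc(C4OCCO4)cc3[C@H]2C(=O)OC)cc1OC | intermediate
11 | [(2R,3S)-2-(4-benzyloxy-3,5-dimethoxyphenyl)-5-(1,3-dioxolan-2-yl)-7-methoxy-2,3-dihydro-1-benzofuran-3-yl]methanol (trans) | c1ccccc1COc1c(OC)cc([C@@H]2Oc3c(OC)cc(C4OCCO4)cc3[C@H]2CO)cc1OC | intermediate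
12 | 4-[(2R,3S)-5-(1,3-dioxolan-2-yl)-3-(hydroxymethyl)-7-methoxy-2,3-dihydro-1-benzofuran-2-yl]-2,6-dimethoxyphenol | COc1cc([C@@H]2Oc3c(OC)cc(C4OCCO4)cc3[C@H]2CO)cc(OC)c1O | intermediate
13 | 2-vinyloxirane (butadiene monoepoxide, racemic) | C=CC1CO1 | starting material
14 | (2S)-2-{4-[(2R,3S)-5-(1,3-dioxolan-2-yl)-3-(hydroxymethyl)-7-methoxy-2,3-dihydro-1-benzofuran-2-yl]-2,6-dimethoxyphenoxy}but-3-en-1-ol | C=C[C@@H](CO)Oc1c(OC)cc([C@@H]2Oc3c(OC)cc(C4OCCO4)cc3[C@H]2CO)cc1OC | intermediate
15 | bis(tert-butyldimethylsilyl) ether of 14 (O9 and O9' silylated; 2S chain, 2R,3S ring) | C=C[C@@H](CO[Si](C)(C)C(C)(C)C)Oc1c(OC)cc([C@@H]2Oc3c(OC)cc(C4OCCO4)cc3[C@H]2CO[Si](C)(C)C(C)(C)C)cc1OC | intermediate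
16 | (3R)-3-{4-[(2R,3S)-3-(tert-butyldimethylsilyloxymethyl)-5-(1,3-dioxolan-2-yl)-7-methoxy-2,3-dihydro-1-benzofuran-2-yl]-2,6-dimethoxyphenoxy}-4-(tert-butyldimethylsilyloxy)butane-1,2-diol (mixture at C2; not isolated) | OCC(O)[C@@H](CO[Si](C)(C)C(C)(C)C)Oc1c(OC)cc([C@@H]2Oc3c(OC)cc(C4OCCO4)cc3[C@H]2CO[Si](C)(C)C(C)(C)C)cc1OC | intermediate
17 | (2R)-2-{4-[(2R,3S)-3-(tert-butyldimethylsilyloxymethyl)-5-(1,3-dioxolan-2-yl)-7-methoxy-2,3-dihydro-1-benzofuran-2-yl]-2,6-dimethoxyphenoxy}-3-(tert-butyldimethylsilyloxy)propanal | O=C[C@@H](CO[Si](C)(C)C(C)(C)C)Oc1c(OC)cc([C@@H]2Oc3c(OC)cc(C4OCCO4)cc3[C@H]2CO[Si](C)(C)C(C)(C)C)cc1OC | intermediate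
18 | 4-bromo-2-methoxyphenol | COc1cc(Br)ccc1O | starting material
19 | (4-bromo-2-methoxyphenoxy)(tert-butyl)dimethylsilane | COc1cc(Br)ccc1O[Si](C)(C)C(C)(C)C | intermediate
20 | [4-(tert-butyldimethylsilyloxy)-3-methoxyphenyl]magnesium bromide (not isolated) | COc1cc([Mg]Br)ccc1O[Si](C)(C)C(C)(C)C | intermediate
21 | (1S,2R)-1-[4-(tert-butyldimethylsilyloxy)-3-methoxyphenyl]-2-{4-[(2R,3S)-3-(tert-butyldimethylsilyloxymethyl)-5-(1,3-dioxolan-2-yl)-7-methoxy-2,3-dihydro-1-benzofuran-2-yl]-2,6-dimethoxyphenoxy}-3-(tert-butyldimethylsilyloxy)propan-1-ol | COc1cc([C@H](O)[C@@H](CO[Si](C)(C)C(C)(C)C)Oc2c(OC)cc([C@@H]3Oc4c(OC)cc(C5OCCO5)cc4[C@H]3CO[Si](C)(C)C(C)(C)C)cc2OC)ccc1O[Si](C)(C)C(C)(C)C | intermediate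
22 | (1S,2R)-2-{4-[(2R,3S)-5-(1,3-dioxolan-2-yl)-3-(hydroxymethyl)-7-methoxy-2,3-dihydro-1-benzofuran-2-yl]-2,6-dimethoxyphenoxy}-1-(4-hydroxy-3-methoxyphenyl)propane-1,3-diol (not isolated) | COc1cc([C@H](O)[C@@H](CO)Oc2c(OC)cc([C@@H]3Oc4c(OC)cc(C5OCCO5)cc4[C@H]3CO)cc2OC)ccc1O | intermediate
23 | (2R,3S)-2-{4-[(1S,2R)-1,3-dihydroxy-1-(4-hydroxy-3-methoxyphenyl)propan-2-yl]oxy-3,5-dimethoxyphenyl}-3-(hydroxymethyl)-7-methoxy-2,3-dihydro-1-benzofuran-5-carbaldehyde (CID53356209) | COc1cc([C@H](O)[C@@H](CO)Oc2c(OC)cc([C@@H]3Oc4c(OC)cc(C=O)cc4[C@H]3CO)cc2OC)ccc1O | target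

## Step count and least certain steps

Total step count: 16. Longest linear sequence: 15 steps (1 to 23 through steps 1–13, 15 and 16; step 14 is a one-step side branch).

**Step 7 (key step).**
- What may go wrong: insufficient discrimination between the two enantiotopic benzylic hydrogens. The 7-methoxy group forces the benzyloxy group out of the plane of ring C and changes the conformation that the catalyst meets, and carbene dimerisation may compete if addition is too fast.
- Fallback (auxiliary plus catalyst, double stereodifferentiation), setting out from 7 and coming back at 11: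
  - saponification (LiOH, THF–H2O) would give 2-{2-[(4-benzyloxy-3,5-dimethoxyphenyl)methoxy]-5-(1,3-dioxolan-2-yl)-3-methoxyphenyl}acetic acid F1;
  - the acid would be esterified (DCC, DMAP) with (R)-2-hydroxy-1-(pyrrolidin-1-yl)propan-1-one F2, made from methyl (R)-lactate and pyrrolidine, to give the (R)-lactamide ester F3;
  - diazo transfer (p-ABSA, DBU) would give the diazo ester F4;
  - Rh2(DOSP)4 [dirhodium tetrakis(N-(4-dodecylphenylsulfonyl)prolinate), one enantiomer] in a hydrocarbon solvent would close the ring to the trans-(2R,3R) lactamide ester F5, the auxiliary and catalyst being used as the matched pair for 2R (the mirror-image auxiliary, again in a matched pair, if the sense proves opposite);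
  - LiBH4 would reduce F5 to 11 with release of the auxiliary, so step 8 is not needed.

**Step 15.**
- What may go wrong: poor facial selectivity, if a chelated transition state (magnesium held by the carbonyl and the aryloxy or methoxy oxygens) competes with the Felkin–Anh mode; also enolisation or β-elimination of the aldehyde by the basic reagent.
- Fallback (reagent-controlled reduction in place of substrate-controlled addition), setting out from 21 as the C7 epimer mixture and coming back at 21: Dess–Martin periodinane with NaHCO3 would give the aryl ketone F6, 1-[4-(tert-butyldimethylsilyloxy)-3-methoxyphenyl]-2-aryloxy-3-silyloxypropan-1-one with 8R kept. Reduction with BH3·SMe2 and (S)-Me-CBS oxazaborolidine, (S)-1-methyl-3,3-diphenyltetrahydro-1H,3H-pyrrolo[1,2-c][1,3,2]oxazaborole, in which the aryl group acts as the large substituent, should then give the 7S alcohol 21.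

**Step 11.**
- What may go wrong: slow attack of the doubly ortho-substituted phenoxide, loss of branched selectivity through re-ionisation of the product allyl aryl ether, or incomplete ligand control at C8.
- Fallback (chiral-pool SN2 etherification in place of the allylic substitution), setting out from 12 and coming back at 17:
  - methyl (S)-glycerate would be silylated at the primary hydroxyl to methyl (2S)-3-(tert-butyldimethylsilyloxy)-2-hydroxypropanoate F7 and converted (Tf2O, 2,6-lutidine) into methyl (2S)-3-(tert-butyldimethylsilyloxy)-2-(trifluoromethylsulfonyloxy)propanoate F8;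
  - the phenoxide of 12 (K2CO3, MeCN, 0 °C) would displace the triflate with inversion to give the (2R)-aryloxy ester F9;
  - silylation of the remaining primary alcohol (TBSCl, imidazole) would give the bis-silyl ester F10;
  - i-Bu2AlH in toluene at −78 °C would reduce F10 to the aldehyde 17, so steps 11 to 13 are bypassed.

**Step 5.**
- What may go wrong: slow transmetalation next to the ortho benzyloxy group, with protodeiodination of 6 taking over.
- Fallback (direct arylation of a diazo ester in place of enolate arylation), setting out from 6 and coming back at 8: 6 would be coupled with methyl diazoacetate at the diazo-bearing C–H (Pd(PPh3)4, Et3N, n-Bu4NBr, MeCN, rt) to give 8 directly, which makes no new compound (F0) and removes step 6.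

## Further compounds

F1 | step 7 | 2-{2-[(4-benzyloxy-3,5-dimethoxyphenyl)methoxy]-5-(1,3-dioxolan-2-yl)-3-methoxyphenyl}acetic acid | OC(=O)Cc1cc(C2OCCO2)cc(OC)c1OCc1cc(OC)c(OCc2ccccc2)c(OC)c1
F2 | step 7 | (R)-2-hydroxy-1-(pyrrolidin-1-yl)propan-1-one | C[C@@H](O)C(=O)N1CCCC1
F3 | step 7 | (2R)-1-oxo-1-(pyrrolidin-1-yl)propan-2-yl 2-{2-[(4-benzyloxy-3,5-dimethoxyphenyl)methoxy]-5-(1,3-dioxolan-2-yl)-3-methoxyphenyl}acetate | C[C@@H](OC(=O)Cc1cc(C2OCCO2)cc(OC)c1OCc1cc(OC)c(OCc2ccccc2)c(OC)c1)C(=O)N1CCCC1
F4 | step 7 | (2R)-1-oxo-1-(pyrrolidin-1-yl)propan-2-yl 2-diazo-2-{2-[(4-benzyloxy-3,5-dimethoxyphenyl)methoxy]-5-(1,3-dioxolan-2-yl)-3-methoxyphenyl}acetate | C[C@@H](OC(=O)C(=[N+]=[N-])c1cc(C2OCCO2)cc(OC)c1OCc1cc(OC)c(OCc2ccccc2)c(OC)c1)C(=O)N1CCCC1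
F5 | step 7 | (2R)-1-oxo-1-(pyrrolidin-1-yl)propan-2-yl (2R,3R)-2-(4-benzyloxy-3,5-dimethoxyphenyl)-5-(1,3-dioxolan-2-yl)-7-methoxy-2,3-dihydro-1-benzofuran-3-carboxylate (trans) | c1ccccc1COc1c(OC)cc([C@@H]2Oc3c(OC)cc(C4OCCO4)cc3[C@H]2C(=O)O[C@H](C)C(=O)N5CCCC5)cc1OC
F6 | step 15 | (2R)-1-[4-(tert-butyldimethylsilyloxy)-3-methoxyphenyl]-2-{4-[(2R,3S)-3-(tert-butyldimethylsilyloxymethyl)-5-(1,3-dioxolan-2-yl)-7-methoxy-2,3-dihydro-1-benzofuran-2-yl]-2,6-dimethoxyphenoxy}-3-(tert-butyldimethylsilyloxy)propan-1-one | COc1cc(C(=O)[C@@H](CO[Si](C)(C)C(C)(C)C)Oc2c(OC)cc([C@@H]3Oc4c(OC)cc(C5OCCO5)cc4[C@H]3CO[Si](C)(C)C(C)(C)C)cc2OC)ccc1O[Si](C)(C)C(C)(C)C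
F7 | step 11 | methyl (2S)-3-(tert-butyldimethylsilyloxy)-2-hydroxypropanoate | COC(=O)[C@H](CO[Si](C)(C)C(C)(C)C)O
F8 | step 11 | methyl (2S)-3-(tert-butyldimethylsilyloxy)-2-(trifluoromethylsulfonyloxy)propanoate | COC(=O)[C@H](CO[Si](C)(C)C(C)(C)C)OS(=O)(=O)C(F)(F)F
F9 | step 11 | methyl (2R)-2-{4-[(2R,3S)-5-(1,3-dioxolan-2-yl)-3-(hydroxymethyl)-7-methoxy-2,3-dihydro-1-benzofuran-2-yl]-2,6-dimethoxyphenoxy}-3-(tert-butyldimethylsilyloxy)propanoate | COC(=O)[C@@H](CO[Si](C)(C)C(C)(C)C)Oc1c(OC)cc([C@@H]2Oc3c(OC)cc(C4OCCO4)cc3[C@H]2CO)cc1OC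
F10 | step 11 | methyl (2R)-2-{4-[(2R,3S)-3-(tert-butyldimethylsilyloxymethyl)-5-(1,3-dioxolan-2-yl)-7-methoxy-2,3-dihydro-1-benzofuran-2-yl]-2,6-dimethoxyphenoxy}-3-(tert-butyldimethylsilyloxy)propanoate | COC(=O)[C@@H](CO[Si](C)(C)C(C)(C)C)Oc1c(OC)cc([C@@H]2Oc3c(OC)cc(C4OCCO4)cc3[C@H]2CO[Si](C)(C)C(C)(C)C)cc1OC
F0 | step 5 | none | none
A1 | alternative 1 | tert-butyl (2S)-2-{4-[(2R,3S)-3-(tert-butyldimethylsilyloxymethyl)-5-(1,3-dioxolan-2-yl)-7-methoxy-2,3-dihydro-1-benzofuran-2-yl]-2,6-dimethoxyphenoxy}-3-(4-hydroxy-3-methoxyphenyl)propyl carbonate (7-deoxy precursor) | COc1cc(C[C@@H](COC(=O)OC(C)(C)C)Oc2c(OC)cc([C@@H]3Oc4c(OC)cc(C5OCCO5)cc4[C@H]3CO[Si](C)(C)C(C)(C)C)cc2OC)ccc1O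
A2 | alternative 1 | ring A para-quinone methide of A1 (4-alkylidene-2-methoxycyclohexa-2,5-dien-1-one; alkene geometry not defined) | COC1=CC(=C[C@@H](COC(=O)OC(C)(C)C)Oc2c(OC)cc([C@@H]3Oc4c(OC)cc(C5OCCO5)cc4[C@H]3CO[Si](C)(C)C(C)(C)C)cc2OC)C=CC1=O
A3 | alternative 1 | (4S,5R)-4-(4-hydroxy-3-methoxyphenyl)-5-{4-[(2R,3S)-3-(tert-butyldimethylsilyloxymethyl)-5-(1,3-dioxolan-2-yl)-7-methoxy-2,3-dihydro-1-benzofuran-2-yl]-2,6-dimethoxyphenoxy}-1,3-dioxan-2-one (trans 7,9-cyclic carbonate) | COc1cc([C@@H]2OC(=O)OC[C@H]2Oc3c(OC)cc([C@@H]4Oc5c(OC)cc(C6OCCO6)cc5[C@H]4CO[Si](C)(C)C(C)(C)C)cc3OC)ccc1O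
A4 | alternative 2 | 3-[(2S)-1-(tert-butyldimethylsilyloxy)-3-(4-hydroxy-3,5-dimethoxyphenyl)propan-2-yl]-4-hydroxy-5-methoxybenzaldehyde | COc1cc(C[C@H](CO[Si](C)(C)C(C)(C)C)c2cc(C=O)cc(OC)c2O)cc(OC)c1O
A5 | alternative 2 | ring B para-quinone methide of A4 (4-alkylidene-2,6-dimethoxycyclohexa-2,5-dien-1-one) | COC1=CC(=C[C@H](CO[Si](C)(C)C(C)(C)C)c2cc(C=O)cc(OC)c2O)C=C(OC)C1=O
A6 | alternative 2 | (2R,3S)-2-(4-hydroxy-3,5-dimethoxyphenyl)-3-(tert-butyldimethylsilyloxymethyl)-7-methoxy-2,3-dihydro-1-benzofuran-5-carbaldehyde | COc1cc([C@@H]2Oc3c(OC)cc(C=O)cc3[C@H]2CO[Si](C)(C)C(C)(C)C)cc(OC)c1O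
A7 | alternative 3 | 4-[(1R)-1-[4-(1,3-dioxolan-2-yl)-2-iodo-6-methoxyphenoxy]prop-2-en-1-yl]-2,6-dimethoxyphenyl 2,2-dimethylpropanoate | CC(C)(C)C(=O)Oc1c(OC)cc([C@@H](C=C)Oc2c(I)cc(C3OCCO3)cc2OC)cc1OC
A8 | alternative 3 | 4-[(2R,3S)-5-(1,3-dioxolan-2-yl)-7-methoxy-3-[(2,2,6,6-tetramethylpiperidin-1-yl)oxymethyl]-2,3-dihydro-1-benzofuran-2-yl]-2,6-dimethoxyphenyl 2,2-dimethylpropanoate (trans) | CC(C)(C)C(=O)Oc1c(OC)cc([C@@H]2Oc3c(OC)cc(C4OCCO4)cc3[C@H]2CON5C(C)(C)CCCC5(C)C)cc1OC
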